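If a flask is fed in equal portions and its product grows with what has already stood in it, I reckon with the exposure x: the sum, over the portions already in, of each one's share of the charge times the intervals between portions since it went in. I want the product at the end of the three new flasks.

| setting | blue | green | violet | Wednesday's | Sunday's | Thursday's |
|---|---|---|---|---|---|---|
| starting material | 0.68 M (in portions, 4) | 0.68 M (in portions, 4) | 0.68 M (in portions, 4) | 0.68 M (in portions, 4) | 0.68 M (in portions, 4) | 0.68 M (in portions, 4) |
| protic impurity | 0.0035 M | 0.011 M | 0.036 M | 0.00400 M | 0.0120 M | 0.0300 M |
| remark | run made earlier; portions every 2.0 min | run made earlier; portions every 2.0 min | run made earlier; portions every 2.0 min | the portions of starting material follow each other after 2.0 min, the first at the start | the portions of starting material follow each other after 2.0 min, the first at the start | the portions of starting material follow each other after 2.0 min, the first at the start |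
| time |  |  |  | 8.0 min | 8.0 min | 8.0 min |

| run | time / min | product / % | starting material / % |
|---|---|---|---|
| blue | 0.500 | 0.2 | 15.1 |
| blue | 1.33 | 0.5 | 15.0 |
| blue | 2.50 | 1.4 | 27.1 |
| blue | 4.00 | 2.8 | 23.6 |
| blue | 6.00 | 6.4 | 33.7 |
| green | 1.00 | 1.0 | 14.8 |
| green | 2.50 | 1.7 | 27.5 |
| green | 3.00 | 2.9 | 25.4 |
| green | 5.00 | 4.3 | 34.8 |
| green | 6.00 | 7.1 | 32.0 |
| violet | 0.500 | 0.4 | 14.1 |
| violet | 1.33 | 0.8 | 12.8 |
| violet | 2.50 | 1.6 | 25.3 |
| violet | 4.00 | 2.6 | 21.4 |
| violet | 6.00 | 5.6 | 31.5 |

(standard deviation of a reading: 0.5 percentage points)

- amount of product at the end, in percent of the starting material charged for Wednesday's, Sunday's, Thursday's, in this order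
- the course of these numbers from the first flask to the last (falls all the way / rises all the way / rises, then falls / falls, then rises / hardly changes)

- a reading or a percentage of product counts all its forms, free or not
- "hardly changes" means that all values lie within two and a half points (for a concentration: within two and a half percent of the largest)

The exposure is 1.50 at 6.00 min and 2.50 at 8.0 min. The blue, green and violet runs read 6.4%, 7.1% and 5.6% of product at 6.00 min, so a first round, scaling their mean by exposure, gives 10.6% for the new flasks, the same for each. But at 0.500 min the violet run reads 14.1% of starting material against 15.1% in the blue run, so I take it that the protic impurity removes, one for one and from the first minutes, a share q of the charge, where q is its concentration over that of the charge, and that x falls by q for each interval. Going round again with this correction, the mean product per unit of corrected exposure, the yield per exposure g, is 4.46%. My row is then 11.0%, 10.8% and 10.4%, a spread of 0.60 percentage points, so the course hardly changes.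

The forecast gives 11.5%, 12% and 10.7%, higher than mine, and calls the course hardly changes: “The impurity has little effect.”

The flasks give 10.3%, 10.1% and 9.74%, and the course hardly changes.

    starting material → intermediate A (k = 0.00110 /s)
    starting material ⇌ intermediate B (K = 1.50, k = 8.50 × 10⁻⁴ /s)
    starting material ⇌ intermediate C (K = 0.550, k = 0.0580 /s)
    intermediate C → product (k = 0.00120 /s)
    intermediate A → product (k = 2.90 × 10⁻⁴ /s)
    crystals ⇌ product, rate k6*(cs6 - [product]) while solid is left; crystals form when [product] > cs6 (solubility = 0.300 M, k = 0.0970 /s)
    starting material + protic impurity → quenched substrate (k = 0.110 /M/s)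

Beside the g of 4.46% from the earlier runs, Wednesday's result gives a yield per exposure of 4.16%, and on Thursday's corrected exposure that value gives 9.66% against the simulated 9.74%. Thursday's product stands where it does in part because of the length of the run and in part because of the backward run from intermediate C to starting material: with the run taken to 80.0 min Thursday's product is 65.3%, and with that way back removed it is 26.2%, against 9.74%.

(The data stem from a simulated flask for an exercise; scatter was added.)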